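**Retrosynthetic overview**

- The route rests on C4 of ring C. It is benzylic to ring E, whose E3' (ortho) and E5' (para) oxygens stabilise positive charge at C4, while C4a of ring A lies para to the C7 oxygen and is tied to C2 through O1.
- Ring C is therefore opened at C4–C4a to the trans C3–C4 epoxide of a 3-benzyloxyphenyl ether. The ether comes from a Mitsunobu inversion at C2, and the epoxy alcohol from an epoxy chalcone whose rings B and E both derive from one aryl bromide.
- Ring F is built afterwards on the ring E bromide: O1–C2 by asymmetric allylic etherification with a ring D vinylphenol, C3=C4 by ring-closing metathesis, and the cis-diol by osmylation anti to ring E.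
- Order of ring formation: epoxide, ring C (key step), ring F; hydrogenolysis of the aryl benzyl ethers is last.

Key step: step 9

Remarks on the chemistry

- Labels: upper flavan rings A, C, B; lower flavan rings D, F, E; ring E carries C2 of ring F at E1' and C4 of ring C at E2'.
- The Mitsunobu etherification inverts C2, so the epoxy alcohol must be the syn (threo) isomer 10. Chelation-controlled hydride reduction of ketone 9 would give the anti isomer and, after inversion, a 2,3-cis flavan. The carbinol is therefore set by a catalyst-controlled transfer hydrogenation.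
- Assumption: the sense of induction of the iridium/phosphoramidite catalyst on carbonate 19 follows that of unhindered cinnamyl carbonates, for which the (Ra,Rc,Rc) ligand gives (R)-1-arylallyl aryl ethers. The (Sa,Sc,Sc) ligand is therefore specified for the (S) ether 23.
- Abbreviation in names: Fl = (2R,3S,4S)-7-(benzyloxy)-3-[(tert-butyldimethylsilyl)oxy]-2-[3,4,5-tris(benzyloxy)phenyl]-3,4-dihydro-2H-chromen-4-yl.

**Route**

Step 1
Reactants: 1 5-bromo-1,2,3-trimethoxybenzene
Product: 2 5-bromobenzene-1,2,3-triol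
Conditions: BBr3 (3.5 equiv), CH2Cl2, −78 °C → rt; H2O
Reagents that add atoms: none
Why: Lewis-acid ether cleavage by BBr3 (bromide attacks the methyl group of the aryloxonium borane) should remove all three methyl groups while the aryl bromide is inert.

Step 2
Reactants: 2 5-bromobenzene-1,2,3-triol
Product: 3 1,2,3-tris(benzyloxy)-5-bromobenzene
Conditions: BnBr (3.3 equiv), K2CO3, DMF, 60 °C, N2
Reagents that add atoms: benzyl bromide BrCc1ccccc1
Why: Williamson etherification of the three phenoxides installs the benzyl groups used on every phenol of the route, under nitrogen because the pyrogallol is air-sensitive in base.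

Step 3
Reactants: 3 1,2,3-tris(benzyloxy)-5-bromobenzene
Product: 5 2,3,4-tris(benzyloxy)-6-bromobenzaldehyde, via aryllithium 4 (not isolated)
Conditions: LiN(i-Pr)2 (1.1 equiv), THF, −78 °C; DMF; H2O
Reagents that add atoms: N,N-dimethylformamide CN(C)C=O
Why: Directed ortho-metalation: the only two ring hydrogens are equivalent and flanked by Br and OBn, so the amide base should deprotonate there at −78 °C (below the temperature of LiBr loss) and DMF formylates the aryllithium.

Step 4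
Reactants: 3 1,2,3-tris(benzyloxy)-5-bromobenzene
Product: 7 1-[3,4,5-tris(benzyloxy)phenyl]ethan-1-one, via aryllithium 6 (not isolated)
Conditions: n-BuLi (1.05 equiv), THF, −78 °C; MeC(O)N(OMe)Me; H2O
Reagents that add atoms: N-methoxy-N-methylacetamide CC(=O)N(C)OC
Why: Lithium–bromine exchange followed by Weinreb ketone synthesis, in which the chelated adduct prevents over-addition, should give the ring B methyl ketone from the same bromide that serves ring E.

Step 5
Reactants: 5 2,3,4-tris(benzyloxy)-6-bromobenzaldehyde; 7 1-[3,4,5-tris(benzyloxy)phenyl]ethan-1-one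
Product: 8 (E)-3-[2,3,4-tris(benzyloxy)-6-bromophenyl]-1-[3,4,5-tris(benzyloxy)phenyl]prop-2-en-1-one
Conditions: KOH, EtOH/THF, rt
Reagents that add atoms: none
Why: Claisen–Schmidt condensation of the non-enolisable aldehyde with the ketone enolate, followed by E1cB dehydration, should give the thermodynamically favoured E enone.

Step 6
Reactants: 8 (E)-chalcone
Product: 9 [(2S,3R)-3-[2,3,4-tris(benzyloxy)-6-bromophenyl]oxiran-2-yl][3,4,5-tris(benzyloxy)phenyl]methanone (trans epoxide)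
Conditions: poly-D-leucine, urea·H2O2, DBU, THF, rt
Reagents that add atoms: urea–hydrogen peroxide adduct OO.NC(N)=O
Why: Juliá–Colonna epoxidation (conjugate addition of hydroperoxide to the enone held on the helical polypeptide, then ring closure) should give the trans epoxy ketone and sets C3 and C4 of ring C; poly-D-leucine is specified because the L-polymer is known to give the (2R,3S) epoxide from chalcone itself.

Step 7
Reactants: 9 trans epoxy ketone
Product: 10 (S)-[(2R,3R)-3-[2,3,4-tris(benzyloxy)-6-bromophenyl]oxiran-2-yl][3,4,5-tris(benzyloxy)phenyl]methanol (syn epoxy alcohol; oxirane geometry as in 9, the C2 label changes by priority only)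
Conditions: RuCl[(R,R)-TsDPEN](p-cymene) (2 mol %), HCO2H/Et3N (1:3), CH2Cl2, 25 °C
Reagents that add atoms: none
Why: Noyori asymmetric transfer hydrogenation of the aryl ketone: the (S,S) catalyst gives (S)-1-phenylethanol from acetophenone, so the (R,R) catalyst with ring B in the aryl position should give the mirror spatial outcome, labelled S here because the oxiranyl carbon outranks the aryl group; no chelating metal is present and the amine-rich formate medium should spare the acid-labile epoxide.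

Step 8
Reactants: 10 syn epoxy alcohol; 11 3-(benzyloxy)phenol
Product: 12 (2S,3R)-2-{(R)-[3-(benzyloxy)phenoxy][3,4,5-tris(benzyloxy)phenyl]methyl}-3-[2,3,4-tris(benzyloxy)-6-bromophenyl]oxirane
Conditions: PPh3, DIAD, toluene, 0 °C → rt
Reagents that add atoms: none
Why: Mitsunobu etherification: the phenoxide displaces the alkoxyphosphonium group with inversion, turning the S carbinol into the R aryl ether needed for the 2,3-trans flavan, and the adjacent epoxide and the meta-alkoxy pattern of ring B disfavour ionisation at this carbon.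

Step 9
Reactants: 12 aryl ether of the trans epoxy alcohol
Product: 13 (2R,3S,4S)-7-(benzyloxy)-4-[2,3,4-tris(benzyloxy)-6-bromophenyl]-2-[3,4,5-tris(benzyloxy)phenyl]-3,4-dihydro-2H-chromen-3-ol (2,3-trans-3,4-trans)
Conditions: BF3·OEt2 (0.3 equiv), CH2Cl2, −78 → −40 °C; Et3N quench
Reagents that add atoms: none
Why: BF3 coordinates the epoxide oxygen and the C4–O bond lengthens first, because positive charge at C4 is delocalised into ring E through the E3' (ortho) and E5' (para) benzyloxy groups, whereas C3 has no such donor. Ring A then attacks C4 through the carbon ortho to the ether oxygen and para to its benzyloxy group (C4a), and rearomatisation releases the C3 hydroxyl; the closest known reaction type is the intramolecular Friedel–Crafts epoxide–arene cyclisation of aryl ethers of 3-aryl-2,3-epoxy alcohols to trans-4-arylchroman-3-ols. Ring C closes in the 6-endo mode (both epoxide carbons end up in the new ring), the 5-exo attack at C3 being electronically unassisted. C4 is set by anti, invertive opening of the trans epoxide, which places ring E trans to the C3 hydroxyl, while C2 and C3 are carried over unchanged, so the chair-like transition state holds ring B, O3 and ring E all equatorial. The step needs C4 over C3 regioselectivity, para over ortho attack on ring A, ring A rather than ring B as the nucleophile and no 1,2-hydride shift; these should be secured by the ring E donors, by crowding at the carbon between the two ring A oxygens, by the six-membered tether (ring B could only close a strained five-membered ring) and by low temperature with substoichiometric acid.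

Step 10
Reactants: 13 4-arylflavan-3-ol
Product: 14 1,2,3-tris(benzyloxy)-5-bromo-4-Fl-benzene (the 3-O-TBS ether of 13)
Conditions: TBSOTf, 2,6-lutidine, CH2Cl2, 0 °C → rt
Reagents that add atoms: tert-butyldimethylsilyl trifluoromethanesulfonate CC(C)(C)[Si](C)(C)OS(=O)(=O)C(F)(F)F
Why: Silylation of the hindered secondary alcohol with the silyl triflate gives an ether that tolerates organolithium, hydride, metathesis and osmylation conditions and is removed by fluoride, so that only aryl benzyl ethers remain for the last step.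

Step 11
Reactants: 14 silyl ether bromide
Product: 16 3,4,5-tris(benzyloxy)-2-Fl-benzaldehyde, via aryllithium 15 (not isolated)
Conditions: n-BuLi (1.1 equiv), THF, −78 °C; DMF; H2O
Reagents that add atoms: N,N-dimethylformamide CN(C)C=O
Why: Lithium–bromine exchange is much faster than any deprotonation at −78 °C, and formylation of the aryllithium with DMF (Bouveault aldehyde synthesis) should give the ring E aldehyde.

Step 12
Reactants: 16 ring E aldehyde
Product: 17 ethyl (E)-3-[3,4,5-tris(benzyloxy)-2-Fl-phenyl]prop-2-enoate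
Conditions: (EtO)2P(O)CH2CO2Et, NaH, THF, 0 °C → rt
Reagents that add atoms: triethyl phosphonoacetate CCOC(=O)CP(=O)(OCC)OCC
Why: Horner–Wadsworth–Emmons olefination with the stabilised phosphonate anion should give the E cinnamate.

Step 13
Reactants: 17 cinnamate ester
Product: 18 (E)-3-[3,4,5-tris(benzyloxy)-2-Fl-phenyl]prop-2-en-1-ol
Conditions: i-Bu2AlH (2.5 equiv), CH2Cl2, −78 °C; Rochelle salt
Reagents that add atoms: none
Why: 1,2-Reduction of the unsaturated ester by the aluminium hydride at low temperature should give the allylic alcohol without touching the silyl or benzyl ethers.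

Step 14
Reactants: 18 cinnamyl alcohol
Product: 19 (E)-3-[3,4,5-tris(benzyloxy)-2-Fl-phenyl]prop-2-en-1-yl methyl carbonate
Conditions: ClCO2Me, pyridine, CH2Cl2, 0 °C
Reagents that add atoms: methyl chloroformate COC(Cl)=O
Why: Acylation of the primary alcohol gives the allylic methyl carbonate, the leaving group that ionises to the allyl iridium complex and releases methoxide as internal base.

Step 15
Reactants: 20 4-(benzyloxy)-2-hydroxybenzaldehyde
Product: 21 5-(benzyloxy)-2-ethenylphenol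
Conditions: Ph3PCH3Br (2.5 equiv), KOt-Bu (2.5 equiv), THF, 0 °C → rt
Reagents that add atoms: methyltriphenylphosphonium bromide C[P+](c1ccccc1)(c1ccccc1)c1ccccc1.[Br-]
Why: Wittig methylenation with an excess of ylide (one equivalent is lost to the phenol) should give the ring D vinylphenol, which is used promptly because it polymerises easily.

Step 16
Reactants: 19 allylic methyl carbonate; 21 5-(benzyloxy)-2-ethenylphenol
Product: 23 4-(benzyloxy)-2-{[(1S)-1-[3,4,5-tris(benzyloxy)-2-Fl-phenyl]prop-2-en-1-yl]oxy}-1-ethenylbenzene, via lithium phenolate 22 (not isolated)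
Conditions: 21, LiN(SiMe3)2, THF, 0 °C; then 19, [Ir(cod)Cl]2 (2 mol %), (Sa,Sc,Sc)-O,O'-(1,1'-binaphthalene-2,2'-diyl) N,N-bis(1-phenylethyl)phosphoramidite (4 mol %, activated with n-PrNH2), THF, 50 °C
Reagents that add atoms: none
Why: Iridium-catalysed asymmetric allylic etherification: the cyclometalated iridium phosphoramidite complex ionises the linear carbonate to an allyl complex that the phenoxide attacks at the aryl-bearing terminus, so the branched ether should form with its configuration (S, the future C2 of ring F) fixed by the ligand and not by the remote upper unit.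

Step 17
Reactants: 23 branched allyl aryl ether
Product: 24 (2S)-7-(benzyloxy)-2-[3,4,5-tris(benzyloxy)-2-Fl-phenyl]-2H-chromene
Conditions: second-generation Grubbs catalyst (H2IMes)(PCy3)Cl2Ru=CHPh (5 mol %), CH2Cl2, 40 °C
Reagents that add atoms: none
Why: Ring-closing metathesis of the styrene and the allyl ether alkene closes ring F as the six-membered 2H-chromene with loss of ethene and without touching the C2 stereocentre.

Step 18
Reactants: 24 2H-chromene
Product: 25 (2R,3S,4S)-7-(benzyloxy)-2-[3,4,5-tris(benzyloxy)-2-Fl-phenyl]-3,4-dihydro-2H-chromene-3,4-diol (2,3-trans-3,4-cis)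
Conditions: OsO4 (5 mol %), NMO, acetone/H2O, rt
Reagents that add atoms: osmium tetroxide O=[Os](=O)(=O)=O; N-methylmorpholine N-oxide C[N+]1([O-])CCOCC1; water O
Why: Upjohn dihydroxylation: OsO4 adds suprafacially to the C3=C4 bond on the face opposite the bulky C2 aryl group, which should give the cis-diol trans to ring E and so set C3 and C4 of ring F.

Step 19
Reactants: 25 silyl-protected diol
Product: 26 (2R,3S,4S)-7-(benzyloxy)-2-{3,4,5-tris(benzyloxy)-2-[(2R,3S,4S)-7-(benzyloxy)-3-hydroxy-2-[3,4,5-tris(benzyloxy)phenyl]-3,4-dihydro-2H-chromen-4-yl]phenyl}-3,4-dihydro-2H-chromene-3,4-diol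
Conditions: Bu4NF, THF, rt
Reagents that add atoms: none
Why: Fluoride cleaves the Si–O bond of the silyl ether under non-acidic conditions that leave the acid-labile benzylic C4 hydroxyl of ring F untouched.

Step 20
Reactants: 26 octabenzyl ether
Product: 27 (2R,3S,4S)-2-{2-[(2R,3S,4S)-3,7-dihydroxy-2-(3,4,5-trihydroxyphenyl)-3,4-dihydro-2H-chromen-4-yl]-3,4,5-trihydroxyphenyl}-3,4-dihydro-2H-chromene-3,4,7-triol (CNP0205451.3)
Conditions: H2 (1 atm), 10% Pd/C, EtOAc/MeOH, rt, stopped at complete debenzylation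
Reagents that add atoms: none
Why: Catalytic hydrogenolysis: only aryl benzyl ethers remain, and under neutral conditions at one atmosphere these should cleave faster than the benzylic C4–OH of ring F or the C2–O1 bonds are reduced.

**Compound list**

1 | 5-bromo-1,2,3-trimethoxybenzene | COc1cc(Br)cc(OC)c1OC | starting material
2 | 5-bromobenzene-1,2,3-triol | Oc1cc(Br)cc(O)c1O | intermediate
3 | 1,2,3-tris(benzyloxy)-5-bromobenzene | Brc1cc(OCc5ccccc5)c(OCc5ccccc5)c(OCc5ccccc5)c1 | intermediate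
4 | [2,3,4-tris(benzyloxy)-6-bromophenyl]lithium | [Li]c1c(Br)cc(OCc5ccccc5)c(OCc5ccccc5)c1OCc5ccccc5 | intermediate
5 | 2,3,4-tris(benzyloxy)-6-bromobenzaldehyde | O=Cc1c(Br)cc(OCc5ccccc5)c(OCc5ccccc5)c1OCc5ccccc5 | intermediate
6 | [3,4,5-tris(benzyloxy)phenyl]lithium | [Li]c1cc(OCc5ccccc5)c(OCc5ccccc5)c(OCc5ccccc5)c1 | intermediate
7 | 1-[3,4,5-tris(benzyloxy)phenyl]ethan-1-one | CC(=O)c1cc(OCc5ccccc5)c(OCc5ccccc5)c(OCc5ccccc5)c1 | intermediate
8 | (E)-3-[2,3,4-tris(benzyloxy)-6-bromophenyl]-1-[3,4,5-tris(benzyloxy)phenyl]prop-2-en-1-one | O=C(/C=C/c1c(Br)cc(OCc5ccccc5)c(OCc5ccccc5)c1OCc5ccccc5)c1cc(OCc5ccccc5)c(OCc5ccccc5)c(OCc5ccccc5)c1 | intermediate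
9 | [(2S,3R)-3-[2,3,4-tris(benzyloxy)-6-bromophenyl]oxiran-2-yl][3,4,5-tris(benzyloxy)phenyl]methanone | O=C(c1cc(OCc5ccccc5)c(OCc5ccccc5)c(OCc5ccccc5)c1)[C@H]1O[C@@H]1c1c(Br)cc(OCc5ccccc5)c(OCc5ccccc5)c1OCc5ccccc5 | intermediate
10 | (S)-[(2R,3R)-3-[2,3,4-tris(benzyloxy)-6-bromophenyl]oxiran-2-yl][3,4,5-tris(benzyloxy)phenyl]methanol (syn) | O[C@@H](c1cc(OCc5ccccc5)c(OCc5ccccc5)c(OCc5ccccc5)c1)[C@H]1O[C@@H]1c1c(Br)cc(OCc5ccccc5)c(OCc5ccccc5)c1OCc5ccccc5 | intermediate
11 | 3-(benzyloxy)phenol | Oc1cccc(OCc5ccccc5)c1 | starting material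
12 | (2S,3R)-2-{(R)-[3-(benzyloxy)phenoxy][3,4,5-tris(benzyloxy)phenyl]methyl}-3-[2,3,4-tris(benzyloxy)-6-bromophenyl]oxirane | c5ccccc5COc1cccc(c1)O[C@H](c1cc(OCc5ccccc5)c(OCc5ccccc5)c(OCc5ccccc5)c1)[C@H]1O[C@@H]1c1c(Br)cc(OCc5ccccc5)c(OCc5ccccc5)c1OCc5ccccc5 | intermediate
13 | (2R,3S,4S)-7-(benzyloxy)-4-[2,3,4-tris(benzyloxy)-6-bromophenyl]-2-[3,4,5-tris(benzyloxy)phenyl]-3,4-dihydro-2H-chromen-3-ol | c5ccccc5COc1ccc2c(c1)O[C@H](c1cc(OCc5ccccc5)c(OCc5ccccc5)c(OCc5ccccc5)c1)[C@@H](O)[C@@H]2c1c(Br)cc(OCc5ccccc5)c(OCc5ccccc5)c1OCc5ccccc5 | intermediate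
14 | 1,2,3-tris(benzyloxy)-5-bromo-4-Fl-benzene (3-O-TBS ether of 13) | c5ccccc5COc1ccc2c(c1)O[C@H](c1cc(OCc5ccccc5)c(OCc5ccccc5)c(OCc5ccccc5)c1)[C@@H](O[Si](C)(C)C(C)(C)C)[C@@H]2c1c(Br)cc(OCc5ccccc5)c(OCc5ccccc5)c1OCc5ccccc5 | intermediate
15 | [3,4,5-tris(benzyloxy)-2-Fl-phenyl]lithium | c5ccccc5COc1ccc2c(c1)O[C@H](c1cc(OCc5ccccc5)c(OCc5ccccc5)c(OCc5ccccc5)c1)[C@@H](O[Si](C)(C)C(C)(C)C)[C@@H]2c1c([Li])cc(OCc5ccccc5)c(OCc5ccccc5)c1OCc5ccccc5 | intermediate
16 | 3,4,5-tris(benzyloxy)-2-Fl-benzaldehyde | c5ccccc5COc1ccc2c(c1)O[C@H](c1cc(OCc5ccccc5)c(OCc5ccccc5)c(OCc5ccccc5)c1)[C@@H](O[Si](C)(C)C(C)(C)C)[C@@H]2c1c(C=O)cc(OCc5ccccc5)c(OCc5ccccc5)c1OCc5ccccc5 | intermediate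
17 | ethyl (E)-3-[3,4,5-tris(benzyloxy)-2-Fl-phenyl]prop-2-enoate | c5ccccc5COc1ccc2c(c1)O[C@H](c1cc(OCc5ccccc5)c(OCc5ccccc5)c(OCc5ccccc5)c1)[C@@H](O[Si](C)(C)C(C)(C)C)[C@@H]2c1c(/C=C/C(=O)OCC)cc(OCc5ccccc5)c(OCc5ccccc5)c1OCc5ccccc5 | intermediate
18 | (E)-3-[3,4,5-tris(benzyloxy)-2-Fl-phenyl]prop-2-en-1-ol | c5ccccc5COc1ccc2c(c1)O[C@H](c1cc(OCc5ccccc5)c(OCc5ccccc5)c(OCc5ccccc5)c1)[C@@H](O[Si](C)(C)C(C)(C)C)[C@@H]2c1c(/C=C/CO)cc(OCc5ccccc5)c(OCc5ccccc5)c1OCc5ccccc5 | intermediate
19 | (E)-3-[3,4,5-tris(benzyloxy)-2-Fl-phenyl]prop-2-en-1-yl methyl carbonate | c5ccccc5COc1ccc2c(c1)O[C@H](c1cc(OCc5ccccc5)c(OCc5ccccc5)c(OCc5ccccc5)c1)[C@@H](O[Si](C)(C)C(C)(C)C)[C@@H]2c1c(/C=C/COC(=O)OC)cc(OCc5ccccc5)c(OCc5ccccc5)c1OCc5ccccc5 | intermediate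
20 | 4-(benzyloxy)-2-hydroxybenzaldehyde | O=Cc1ccc(OCc5ccccc5)cc1O | starting material
21 | 5-(benzyloxy)-2-ethenylphenol | C=Cc1ccc(OCc5ccccc5)cc1O | intermediate
22 | lithium 5-(benzyloxy)-2-ethenylphenolate | C=Cc1ccc(OCc5ccccc5)cc1O[Li] | intermediate
23 | 4-(benzyloxy)-2-{[(1S)-1-[3,4,5-tris(benzyloxy)-2-Fl-phenyl]prop-2-en-1-yl]oxy}-1-ethenylbenzene | c5ccccc5COc1ccc2c(c1)O[C@H](c1cc(OCc5ccccc5)c(OCc5ccccc5)c(OCc5ccccc5)c1)[C@@H](O[Si](C)(C)C(C)(C)C)[C@@H]2c1c([C@H](C=C)Oc3cc(OCc5ccccc5)ccc3C=C)cc(OCc5ccccc5)c(OCc5ccccc5)c1OCc5ccccc5 | intermediate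
24 | (2S)-7-(benzyloxy)-2-[3,4,5-tris(benzyloxy)-2-Fl-phenyl]-2H-chromene | c5ccccc5COc1ccc2c(c1)O[C@H](c1cc(OCc5ccccc5)c(OCc5ccccc5)c(OCc5ccccc5)c1)[C@@H](O[Si](C)(C)C(C)(C)C)[C@@H]2c1c([C@H]2Oc3cc(OCc5ccccc5)ccc3C=C2)cc(OCc5ccccc5)c(OCc5ccccc5)c1OCc5ccccc5 | intermediate
25 | (2R,3S,4S)-7-(benzyloxy)-2-[3,4,5-tris(benzyloxy)-2-Fl-phenyl]-3,4-dihydro-2H-chromene-3,4-diol | c5ccccc5COc1ccc2c(c1)O[C@H](c1cc(OCc5ccccc5)c(OCc5ccccc5)c(OCc5ccccc5)c1)[C@@H](O[Si](C)(C)C(C)(C)C)[C@@H]2c1c([C@H]2Oc3cc(OCc5ccccc5)ccc3[C@H](O)[C@@H]2O)cc(OCc5ccccc5)c(OCc5ccccc5)c1OCc5ccccc5 | intermediate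
26 | (2R,3S,4S)-7-(benzyloxy)-2-{3,4,5-tris(benzyloxy)-2-[(2R,3S,4S)-7-(benzyloxy)-3-hydroxy-2-[3,4,5-tris(benzyloxy)phenyl]-3,4-dihydro-2H-chromen-4-yl]phenyl}-3,4-dihydro-2H-chromene-3,4-diol | c5ccccc5COc1ccc2c(c1)O[C@H](c1cc(OCc5ccccc5)c(OCc5ccccc5)c(OCc5ccccc5)c1)[C@@H](O)[C@@H]2c1c([C@H]2Oc3cc(OCc5ccccc5)ccc3[C@H](O)[C@@H]2O)cc(OCc5ccccc5)c(OCc5ccccc5)c1OCc5ccccc5 | intermediate
27 | (2R,3S,4S)-2-{2-[(2R,3S,4S)-3,7-dihydroxy-2-(3,4,5-trihydroxyphenyl)-3,4-dihydro-2H-chromen-4-yl]-3,4,5-trihydroxyphenyl}-3,4-dihydro-2H-chromene-3,4,7-triol | Oc1ccc2c(c1)O[C@H](c1cc(O)c(O)c(O)c1)[C@@H](O)[C@@H]2c1c([C@H]2Oc3cc(O)ccc3[C@H](O)[C@@H]2O)cc(O)c(O)c1O | target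

**Step count and risks**

Total step count: 20. Longest linear sequence: 18 steps (steps 1, 2, 3, 5 to 14 and 16 to 20; steps 4 and 15 are side branches).

Steps most likely to fail

1. Step 9 (epoxide–arene closure of ring C). What may go wrong: a 1,2-hydride shift from C3 to the developing C4 cation (Meinwald rearrangement to a ketone), capture of C4 by ring B, ionisation of the C2–O bond, or loss of stereospecificity through a long-lived cation. Fallback, setting out from 12 and returning at 13: the ring opening is separated from the ring closure and the C4 configuration is placed under neighbouring-group control. Mild acid methanolysis of 12 (PPTS, MeOH/CH2Cl2, 0 °C) should open the epoxide at the benzylic carbon with inversion to the methoxy alcohol (1S,2S,3R)-3-[3-(benzyloxy)phenoxy]-1-methoxy-1-[2,3,4-tris(benzyloxy)-6-bromophenyl]-3-[3,4,5-tris(benzyloxy)phenyl]propan-2-ol F1. Acetylation (Ac2O, pyridine, DMAP) gives the acetate (1S,2S,3R)-3-[3-(benzyloxy)phenoxy]-1-methoxy-1-[2,3,4-tris(benzyloxy)-6-bromophenyl]-3-[3,4,5-tris(benzyloxy)phenyl]propan-2-yl acetate F2. Ionisation of the benzylic methyl ether with TMSOTf (CH2Cl2, −78 °C) forms a 1,3-dioxolan-2-ylium ion bridging C3 and C4, which blocks the hydride shift and directs ring A to attack C4 anti to the C3 oxygen; this gives (2R,3S,4S)-7-(benzyloxy)-4-[2,3,4-tris(benzyloxy)-6-bromophenyl]-2-[3,4,5-tris(benzyloxy)phenyl]-3,4-dihydro-2H-chromen-3-yl acetate F3. Methanolysis (K2CO3, MeOH) returns 13.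

2. Step 16 (iridium-catalysed allylic etherification). What may go wrong: slow ionisation of the ortho-hindered cinnamyl carbonate, attack at the unsubstituted terminus giving the linear ether, or weak facial control at the new stereocentre. Fallback, setting out from 18 and returning at 23: the stereocentre is set by an epoxidation and an invertive opening instead. Sharpless asymmetric epoxidation of 18 (Ti(Oi-Pr)4, L-(+)-diethyl tartrate, t-BuOOH, 4 Å sieves, CH2Cl2, −20 °C) should give [(2S,3S)-3-[3,4,5-tris(benzyloxy)-2-Fl-phenyl]oxiran-2-yl]methanol F4. Opening at the benzylic C3 by the phenoxide of 21 (NaOH, dioxane/H2O, 60 °C) with inversion gives (2S,3R)-3-[5-(benzyloxy)-2-ethenylphenoxy]-3-[3,4,5-tris(benzyloxy)-2-Fl-phenyl]propane-1,2-diol F5. Thiocarbonyldiimidazole converts the diol into its cyclic thionocarbonate, the 1,3-dioxolane-2-thione of F5, F6. Corey–Winter olefination (1,3-dimethyl-2-phenyl-1,3,2-diazaphospholidine, THF, 40 °C) then gives the terminal alkene 23.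

3. Step 7 (catalyst-controlled reduction). What may go wrong: insufficient catalyst control over the substrate bias, giving a mixture at the carbinol, or opening of the epoxide by formate. Fallback, setting out from 9 and returning at 10: substrate control followed by inversion. Chelation-controlled reduction with Zn(BH4)2 (Et2O, −20 °C) should give the anti alcohol (R)-[(2R,3R)-3-[2,3,4-tris(benzyloxy)-6-bromophenyl]oxiran-2-yl][3,4,5-tris(benzyloxy)phenyl]methanol F7. Mitsunobu esterification with 4-nitrobenzoic acid (PPh3, DIAD, THF) inverts the carbinol to (S)-[(2S,3R)-3-[2,3,4-tris(benzyloxy)-6-bromophenyl]oxiran-2-yl][3,4,5-tris(benzyloxy)phenyl]methyl 4-nitrobenzoate F8. Methanolysis (K2CO3, MeOH, 0 °C) gives 10.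

**Further compounds**

F1 | step 9 | (1S,2S,3R)-3-[3-(benzyloxy)phenoxy]-1-methoxy-1-[2,3,4-tris(benzyloxy)-6-bromophenyl]-3-[3,4,5-tris(benzyloxy)phenyl]propan-2-ol | c5ccccc5COc1cccc(c1)O[C@H](c1cc(OCc5ccccc5)c(OCc5ccccc5)c(OCc5ccccc5)c1)[C@@H](O)[C@@H](OC)c1c(Br)cc(OCc5ccccc5)c(OCc5ccccc5)c1OCc5ccccc5
F2 | step 9 | (1S,2S,3R)-3-[3-(benzyloxy)phenoxy]-1-methoxy-1-[2,3,4-tris(benzyloxy)-6-bromophenyl]-3-[3,4,5-tris(benzyloxy)phenyl]propan-2-yl acetate | c5ccccc5COc1cccc(c1)O[C@H](c1cc(OCc5ccccc5)c(OCc5ccccc5)c(OCc5ccccc5)c1)[C@@H](OC(C)=O)[C@@H](OC)c1c(Br)cc(OCc5ccccc5)c(OCc5ccccc5)c1OCc5ccccc5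
F3 | step 9 | (2R,3S,4S)-7-(benzyloxy)-4-[2,3,4-tris(benzyloxy)-6-bromophenyl]-2-[3,4,5-tris(benzyloxy)phenyl]-3,4-dihydro-2H-chromen-3-yl acetate | c5ccccc5COc1ccc2c(c1)O[C@H](c1cc(OCc5ccccc5)c(OCc5ccccc5)c(OCc5ccccc5)c1)[C@@H](OC(C)=O)[C@@H]2c1c(Br)cc(OCc5ccccc5)c(OCc5ccccc5)c1OCc5ccccc5
F4 | step 16 | [(2S,3S)-3-[3,4,5-tris(benzyloxy)-2-Fl-phenyl]oxiran-2-yl]methanol | c5ccccc5COc1ccc2c(c1)O[C@H](c1cc(OCc5ccccc5)c(OCc5ccccc5)c(OCc5ccccc5)c1)[C@@H](O[Si](C)(C)C(C)(C)C)[C@@H]2c1c([C@@H]2O[C@H]2CO)cc(OCc5ccccc5)c(OCc5ccccc5)c1OCc5ccccc5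
F5 | step 16 | (2S,3R)-3-[5-(benzyloxy)-2-ethenylphenoxy]-3-[3,4,5-tris(benzyloxy)-2-Fl-phenyl]propane-1,2-diol | c5ccccc5COc1ccc2c(c1)O[C@H](c1cc(OCc5ccccc5)c(OCc5ccccc5)c(OCc5ccccc5)c1)[C@@H](O[Si](C)(C)C(C)(C)C)[C@@H]2c1c([C@H]([C@@H](O)CO)Oc3cc(OCc5ccccc5)ccc3C=C)cc(OCc5ccccc5)c(OCc5ccccc5)c1OCc5ccccc5
F6 | step 16 | cyclic thionocarbonate (1,3-dioxolane-2-thione) of diol F5 | c5ccccc5COc1ccc2c(c1)O[C@H](c1cc(OCc5ccccc5)c(OCc5ccccc5)c(OCc5ccccc5)c1)[C@@H](O[Si](C)(C)C(C)(C)C)[C@@H]2c1c([C@H]([C@@H]3COC(=S)O3)Oc4cc(OCc5ccccc5)ccc4C=C)cc(OCc5ccccc5)c(OCc5ccccc5)c1OCc5ccccc5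
F7 | step 7 | (R)-[(2R,3R)-3-[2,3,4-tris(benzyloxy)-6-bromophenyl]oxiran-2-yl][3,4,5-tris(benzyloxy)phenyl]methanol (anti) | O[C@H](c1cc(OCc5ccccc5)c(OCc5ccccc5)c(OCc5ccccc5)c1)[C@H]1O[C@@H]1c1c(Br)cc(OCc5ccccc5)c(OCc5ccccc5)c1OCc5ccccc5
F8 | step 7 | (S)-[(2S,3R)-3-[2,3,4-tris(benzyloxy)-6-bromophenyl]oxiran-2-yl][3,4,5-tris(benzyloxy)phenyl]methyl 4-nitrobenzoate | O=C(c1ccc(cc1)[N+](=O)[O-])O[C@@H](c1cc(OCc5ccccc5)c(OCc5ccccc5)c(OCc5ccccc5)c1)[C@H]1O[C@@H]1c1c(Br)cc(OCc5ccccc5)c(OCc5ccccc5)c1OCc5ccccc5
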